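Germacrane numbering is used for every compound: ring C1–C10, lactone C6–O–C12(=O)–C11–C7, C13 = methylene on C11, C14 on C10, C15 on C4.
Retrosynthesis: the C8 ester, the C10–C14 bond, C13 and the lactone C6–O bond are cut first. This leads back to a ten-membered enynone with a C6 ketone, a cis C4=C5 alkene and a C1≡C10 alkyne.
Enabling feature: C1 and C6 face each other 1,5 across the ten-membered ring. An added C1–C6 bond therefore gives a decalin made of ring A (C1–C6, already holding the cis C4=C5 alkene and C15) and ring B (C1, C6–C10). As a C1,C6-epoxide next to a C10 ketone, that bond can be cut again.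
Forward: 7-methoxy-2-tetralone supplies ring B and the arene precursor of ring A. C11–C12 is added by alkylation, ring A is dearomatised (Birch), and the methoxy-bearing C4 is changed to C4–C15 through a dienyl triflate. The epoxy ketone is then made and fragmented, the lactone ring is closed, and C13, C14 and the isovalerate are added.
Stereochemistry: C7 and C8 come from one dynamic-kinetic transfer hydrogenation. The transient C10 carbinol (CBS reduction) steers the epoxide. C6 comes from Felkin–Anh hydride addition followed by inversion in the lactone closure. The C4=C5 geometry comes from ring A, and the C1=C10 geometry from a syn hydrosilylation tethered to O8.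

Key step: step 15

Assumption: in step 2 the (R,R)-catalyst is taken to give the 8R carbinol, by analogy with aryl ketones with the benzylic C7 flank in the place of the aryl group; the mirror-image catalyst is equally available.

Step 1
Reactants: 1 7-methoxy-2-tetralone; 2 methyl bromoacetate
Product: 4 methyl (±)-2-(7-methoxy-2-oxo-1,2,3,4-tetrahydronaphthalen-1-yl)acetate, via pyrrolidine enamine 3 (not isolated)
Conditions: pyrrolidine, toluene, reflux (−H2O); BrCH2CO2Me, MeCN, reflux; AcOH/H2O, rt
Reagents that add atoms: methyl bromoacetate BrCC(=O)OC; water O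
Why: Stork enamine alkylation: a 2-tetralone forms only the styrene-type C7=C8 enamine, so the bromoacetate is attacked by the benzylic carbon C7 alone and hydrolysis returns the ketone, with C7 racemic and deliberately labile.

Step 2
Reactants: 4 methyl (±)-2-(7-methoxy-2-oxo-1,2,3,4-tetrahydronaphthalen-1-yl)acetate
Product: 6 cis-lactone (3aR,9bS)-8-methoxy-3a,4,5,9b-tetrahydronaphtho[2,1-b]furan-2(1H)-one, via cis-hydroxy ester 5 (not isolated)
Conditions: RuCl(p-cymene)[(R,R)-TsDPEN] (cat.), HCO2H/Et3N, rt; then TsOH·H2O (cat.), toluene, 60 °C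
Reagents that add atoms: none
Why: Noyori–Ikariya transfer hydrogenation under dynamic kinetic resolution, as known for 1-substituted 2-tetralones: Et3N racemises the benzylic α-keto C7–H faster than reduction, the catalyst selects one enantiomer and adds hydride anti to the pseudo-axial side chain, which sets C8 and C7 cis, and the cis γ-hydroxy ester lactonises.

Step 3
Reactants: 6 cis-lactone
Product: 7 keto lactone (3aR,9bS)-8-methoxy-3a,4-dihydronaphtho[2,1-b]furan-2,5(1H,9bH)-dione (C10 ketone)
Conditions: CrO3, AcOH/H2O, 10 °C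
Reagents that add atoms: chromium trioxide O=[Cr](=O)=O
Why: Benzylic oxidation: only the C10 methylene lies para to the methoxy group, as in the oxidation of 6-methoxytetralin to 6-methoxy-1-tetralone, and the cold acidic medium should avoid E1cB loss of the β-acyloxy group.

Step 4
Reactants: 7 keto lactone
Product: 8 (3aR,5R,9bS)-5-hydroxy-8-methoxy-3a,4,5,9b-tetrahydronaphtho[2,1-b]furan-2(1H)-one (10-OH trans to O8)
Conditions: (S)-Me-CBS [(S)-1-methyl-3,3-diphenyltetrahydro-1H,3H-pyrrolo[1,2-c][1,3,2]oxazaborole] (cat.), BH3·SMe2, THF, −20 °C; MeOH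
Reagents that add atoms: none
Why: Corey–Bakshi–Shibata reduction: 1-tetralones are standard substrates, the (S)-catalyst gives the (R)-benzylic alcohol (10-OH on the face away from the lactone ring), and the non-basic medium does not trigger β-elimination.

Step 5
Reactants: 8 hydroxy lactone
Product: 11 (3aR,5R,9bS)-5-hydroxy-1,3a,4,5,6,7,9,9b-octahydronaphtho[2,1-b]furan-2,8-dione (C4 ketone; C1=C6 alkene; 10-OH), via lithium carboxylate 9 (not isolated), via dihydroanisole 10 (not isolated)
Conditions: LiOH, THF/H2O, rt, evaporation to dryness; Li, NH3(l), THF, t-BuOH, −78 to −33 °C; NH4Cl; (CO2H)2, THF/H2O, rt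
Reagents that add atoms: water O; lithium hydroxide [Li+].[OH-]
Why: Birch reduction: with the lactone opened all oxygen functions are anionic and inert, the benzylic C10–O sits para to OMe where the radical anion has a node, protonation falls on C2 and C5 as in 6-methoxytetralin, and oxalic acid then frees the unconjugated C4 ketone and recloses the cis lactone.

Step 6
Reactants: 11 enone lactone
Product: 12 10-O-triethylsilyl ether of 11
Conditions: Et3SiCl, imidazole, CH2Cl2, 0 °C
Reagents that add atoms: chlorotriethylsilane CC[Si](Cl)(CC)CC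
Why: Silyl ether protection of the only hydroxyl, needed because a free alkoxide would compete for the triflating agent in step 7, with a base too weak to conjugate the enone.

Step 7
Reactants: 12 TES ether
Product: 14 C4 dienyl triflate (diene C4=C5–C6=C1), via potassium dienolate 13 (not isolated)
Conditions: KN(SiMe3)2, THF, −78 °C; Comins' reagent, −78 °C
Reagents that add atoms: Comins' reagent FC(F)(F)S(=O)(=O)N(c1ccc(Cl)cn1)S(=O)(=O)C(F)(F)F
Why: Enol triflate formation: the C5 protons lie between the ketone and the C1=C6 alkene and are far more acidic than C3–H or the lactone C11–H, so the linear dienolate forms and O-sulfonylation fixes the ring A 1,3-diene in the required place.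

Step 8
Reactants: 14 dienyl triflate; 15 (tributylstannyl)methanol
Product: 16 C4-hydroxymethyl diene (C15–OH)
Conditions: Pd(PPh3)4 (cat.), LiCl, THF, 60 °C
Reagents that add atoms: (tributylstannyl)methanol CCCC[Sn](CCCC)(CCCC)CO
Why: Stille coupling with zerovalent palladium: hydroxymethylation of enol triflates with this stannane is established, and it forms C4–C15 without touching the lactone or the silyl ether.

Step 9
Reactants: 16 dienyl methanol
Product: 17 15-O-TBDPS ether of 16
Conditions: t-BuPh2SiCl, imidazole, CH2Cl2, 0 °C to rt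
Reagents that add atoms: tert-butylchlorodiphenylsilane CC(C)(C)[Si](Cl)(c1ccccc1)c1ccccc1
Why: Silyl ether protection of the primary allylic alcohol with the group that must outlast both TES and TBS and that keeps C15–OH from directing the epoxidation to C4=C5.

Step 10
Reactants: 17 TBDPS ether
Product: 18 8-hydroxy N,N-dimethylamide (O8–C12 lactone opened)
Conditions: Me2NH (THF solution), AlMe3, CH2Cl2, 0 °C to rt
Reagents that add atoms: dimethylamine CNC
Why: Aluminium amide aminolysis of a lactone: the γ-hydroxy amide does not relactonise under neutral conditions, so O8 and C12 are separated and C12 gains the amide oxygen needed in step 17.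

Step 11
Reactants: 18 hydroxy amide
Product: 19 8-O-TBS ether of 18
Conditions: t-BuMe2SiOTf, 2,6-lutidine, CH2Cl2, −78 to 0 °C
Reagents that add atoms: tert-butyldimethylsilyl triflate CC(C)(C)[Si](C)(C)OS(=O)(=O)C(F)(F)F
Why: Silyl ether protection with the reactive triflate, which covers the hindered secondary 8-OH before it can close back on C12.

Step 12
Reactants: 19 tris-silyl ether
Product: 20 dienol (10-OH free; 8-OTBS and 15-OTBDPS kept)
Conditions: HF·pyridine, pyridine, THF, 0 °C
Reagents that add atoms: none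
Why: Selective desilylation: a TES ether is cleaved far faster than TBS or TBDPS, and the buffered fluoride medium avoids ionising the dienylic alcohol.

Step 13
Reactants: 20 dienol
Product: 21 1,6-epoxy-10-ol (epoxide syn to 10-OH and anti to the C7 and C8 substituents)
Conditions: VO(acac)2 (cat.), t-BuOOH (decane), CH2Cl2, 0 °C
Reagents that add atoms: tert-butyl hydroperoxide CC(C)(C)OO
Why: Vanadium-catalysed hydroxyl-directed epoxidation of a cyclohexenol: the pseudo-axial 10-OH delivers oxygen to C1=C6 on its own open face, while C4=C5 has no free directing hydroxyl.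

Step 14
Reactants: 21 epoxy alcohol
Product: 22 1,6-epoxy-10-ketone (C4=C5 alkene; 8-OTBS; C12 dimethylamide; 15-OTBDPS)
Conditions: Dess–Martin periodinane, NaHCO3, CH2Cl2, 0 °C to rt
Reagents that add atoms: none
Why: Dess–Martin oxidation: the buffered neutral oxidant should convert the only free alcohol into the ketone without opening the vinyl epoxide or eliminating the β-silyloxy group.

Step 15
Reactants: 22 epoxy ketone
Product: 24 ten-membered enynone (C6 ketone; C4=C5 cis in the ring; C1≡C10; C7 and C8 as in the target), via tosylhydrazone 23 (not isolated)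
Conditions: TsNHNH2, AcOH/CH2Cl2 (1:1), −20 °C to rt
Reagents that add atoms: none
Why: Eschenmoser–Tanabe fragmentation: the hydrazide condenses with the C10 ketone to give 23, whose N–H end pushes open the C1–O bond of the neighbouring epoxide and leaves a C10=C1 azoalkene with the oxygen on C6. That oxygen then becomes the C6 carbonyl while C1–C6 breaks, C1≡C10 forms and N2 and toluenesulfinate depart in one Grob-type sequence. The closest known case is the epoxide of bicyclo[4.4.0]dec-1(6)-en-2-one, which gives cyclodec-5-ynone under these conditions, so only the substitution is new. The ten-membered ring is not closed by bond formation but appears when the bond shared by rings A and B is cut; no stereocentre is created, both epoxide centres vanish, C7 and C8 are untouched, and the cis C4=C5 geometry is the one ring A enforced. The step needs chemoselectivity only: the ketone is the sole carbonyl that condenses (the amide is inert), the cold weakly acidic medium should spare the silyl ethers, the vinyl epoxide and the β-silyloxy ketones, and cleavage is helped because the new carbonyl is formed conjugated to C4=C5.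

Step 16
Reactants: 24 enynone
Product: 25 (6S)-allylic alcohol (6-epi with respect to the target)
Conditions: NaBH4, CeCl3·7H2O, MeOH, −78 °C
Reagents that add atoms: none
Why: Luche 1,2-reduction under Felkin–Anh control: the ring bond C7–C8 stands perpendicular to the carbonyl, so hydride should enter from the open peripheral face anti to C8 and past H7, which gives the 6S alcohol, and the amide cannot lactonise under these conditions.

Step 17
Reactants: 25 (6S)-alcohol
Product: 28 trans-fused 6,12-lactone (6R; 8-OTBS; 15-OTBDPS; C1≡C10), via allylic mesylate 26 (not isolated), via iminium ether mesylate salt 27 (not isolated)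
Conditions: Ms2O, i-Pr2NEt, CH2Cl2, −40 to 0 °C; then aq. NaHCO3, THF, rt
Reagents that add atoms: water O
Why: Neighbouring-group displacement (5-exo-tet SN2) of the allylic mesylate by the amide oxygen inverts C6 to the required 6R configuration, hydrolysis of the iminium ether gives the lactone, and the anhydride keeps chloride out of the flask.

Step 18
Reactants: 28 lactone; 29 Eschenmoser's salt
Product: 33 α-methylene lactone, via lithium enolate 30 (not isolated), via Mannich base 31 (not isolated), via ammonium iodide 32 (not isolated)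
Conditions: LiN(i-Pr)2, THF, −78 °C; [CH2=NMe2]I, −78 °C to rt; MeI, THF, rt; aq. NaHCO3, CH2Cl2, rt
Reagents that add atoms: Eschenmoser's salt C[N+](C)=C.[I-]
Why: Standard α-methylenation (Mannich reaction, quaternisation, elimination), placed here because the lactone is the only enolisable carbonyl while O8 is still silylated and the isovalerate is absent.

Step 19
Reactants: 33 α-methylene lactone
Product: 34 8-hydroxy α-methylene lactone (15-OTBDPS kept)
Conditions: HF (48 % aq.), MeCN, 0 °C
Reagents that add atoms: none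
Why: Selective desilylation: under acidic fluoride a TBS ether is lost much faster than a TBDPS ether, and the medium is neither basic nor nucleophilic enough to move the lactone or add to the methylene group.

Step 20
Reactants: 34 homopropargylic alcohol
Product: 36 cyclic vinylsiloxane (O8–SiMe2–C10; C1=C10 cis in the ring), via dimethylsilyl ether 35 (not isolated)
Conditions: (HMe2Si)2NH, THF, rt, evaporation; Pt2[(CH2=CHSiMe2)2O]3 (cat.), THF, rt
Reagents that add atoms: 1,1,3,3-tetramethyldisilazane C[SiH](C)N[SiH](C)C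
Why: Intramolecular syn hydrosilylation of a homopropargylic silyl ether with zerovalent platinum: the 5-exo-dig mode puts silicon on the near alkyne carbon C10 and hydrogen on C1 from the same side, which leaves C2 and C9 cis.

Step 21
Reactants: 36 cyclic vinylsiloxane
Product: 37 C10 vinyl iodide with free 8-OH
Conditions: N-iodosuccinimide, (CF3)2CHOH/CH2Cl2, 0 °C; aq. Na2S2O3/NaHCO3
Reagents that add atoms: N-iodosuccinimide O=C1CCC(=O)N1I
Why: Iododesilylation: ipso attack of the iodonium source gives a β-silyl cation that loses silicon with retention in this solvent, inversion would force a trans alkene into the ring, and the silicon residue on O8 falls off on aqueous work-up.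

Step 22
Reactants: 37 hydroxy vinyl iodide; 38 isovaleric anhydride
Product: 39 8-O-isovalerate of 37
Conditions: (i-PrCH2CO)2O, DMAP, pyridine, CH2Cl2, 0 °C to rt
Reagents that add atoms: isovaleric anhydride CC(C)CC(=O)OC(=O)CC(C)C
Why: DMAP-catalysed acylation of the only free hydroxyl, done before C14–OH exists so that no differentiation of alcohols is needed.

Step 23
Reactants: 39 vinyl iodide isovalerate; 15 (tributylstannyl)methanol
Product: 40 15-O-TBDPS ether of the target
Conditions: Pd2(dba)3 (cat.), AsPh3, N-methylpyrrolidone, 50 °C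
Reagents that add atoms: (tributylstannyl)methanol CCCC[Sn](CCCC)(CCCC)CO
Why: Stille coupling with retention of the alkene geometry forms C10–C14 directly at the alcohol level, and the arsine ligand speeds transmetalation so that the vinylpalladium species is intercepted before it can engage the methylene lactone.

Step 24
Reactants: 40 silyl ether
Product: 41 target CNP0199826.1
Conditions: Bu4NF, AcOH, THF, 0 °C to rt
Reagents that add atoms: none
Why: Fluoride desilylation buffered with acetic acid removes the last silyl group without acyl migration, lactone opening or addition to the methylene lactone.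

Compound list
1 | 7-methoxy-2-tetralone | O=C1CCc2ccc(OC)cc2C1 | starting material
2 | methyl bromoacetate | BrCC(=O)OC | starting material
3 | 1-(7-methoxy-3,4-dihydronaphthalen-2-yl)pyrrolidine | COc1ccc2CCC(=Cc2c1)N1CCCC1 | intermediate
4 | methyl (±)-2-(7-methoxy-2-oxo-1,2,3,4-tetrahydronaphthalen-1-yl)acetate | COC(=O)CC1C(=O)CCc2ccc(OC)cc21 | intermediate
5 | methyl 2-[(1S,2R)-2-hydroxy-7-methoxy-1,2,3,4-tetrahydronaphthalen-1-yl]acetate | C1C[C@@H](O)[C@@H](CC(=O)OC)c2cc(OC)ccc21 | intermediate
6 | (3aR,9bS)-8-methoxy-3a,4,5,9b-tetrahydronaphtho[2,1-b]furan-2(1H)-one | C1C[C@@H](OC(=O)C2)[C@@H]2c3cc(OC)ccc31 | intermediate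
7 | (3aR,9bS)-8-methoxy-3a,4-dihydronaphtho[2,1-b]furan-2,5(1H,9bH)-dione | O=C1C[C@@H](OC(=O)C2)[C@@H]2c3cc(OC)ccc31 | intermediate
8 | (3aR,5R,9bS)-5-hydroxy-8-methoxy-3a,4,5,9b-tetrahydronaphtho[2,1-b]furan-2(1H)-one | O[C@@H]1C[C@@H](OC(=O)C2)[C@@H]2c3cc(OC)ccc31 | intermediate
9 | lithium 2-[(1S,2R,4R)-2,4-dihydroxy-7-methoxy-1,2,3,4-tetrahydronaphthalen-1-yl]acetate | O[C@@H]1C[C@@H](O)[C@@H](CC(=O)[O-])c2cc(OC)ccc21.[Li+] | intermediate
10 | lithium 2-[(1S,2R,4R)-2,4-dihydroxy-7-methoxy-1,2,3,4,5,8-hexahydronaphthalen-1-yl]acetate | O[C@@H]1C[C@@H](O)[C@@H](CC(=O)[O-])C2=C1CC=C(OC)C2.[Li+] | intermediate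
11 | (3aR,5R,9bS)-5-hydroxy-1,3a,4,5,6,7,9,9b-octahydronaphtho[2,1-b]furan-2,8-dione | O[C@@H]1C[C@@H](OC(=O)C2)[C@@H]2C3=C1CCC(=O)C3 | intermediate
12 | 10-O-TES ether of 11 | CC[Si](CC)(CC)O[C@@H]1C[C@@H](OC(=O)C2)[C@@H]2C3=C1CCC(=O)C3 | intermediate
13 | potassium C4 dienolate of 12 | CC[Si](CC)(CC)O[C@@H]1C[C@@H](OC(=O)C2)[C@@H]2C3=C1CCC([O-])=C3.[K+] | intermediate
14 | C4 dienyl triflate | CC[Si](CC)(CC)O[C@@H]1C[C@@H](OC(=O)C2)[C@@H]2C3=C1CCC(OS(=O)(=O)C(F)(F)F)=C3 | intermediate
15 | (tributylstannyl)methanol | CCCC[Sn](CCCC)(CCCC)CO | starting material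
16 | C4-hydroxymethyl diene lactone | CC[Si](CC)(CC)O[C@@H]1C[C@@H](OC(=O)C2)[C@@H]2C3=C1CCC(CO)=C3 | intermediate
17 | 15-O-TBDPS ether of 16 | CC[Si](CC)(CC)O[C@@H]1C[C@@H](OC(=O)C2)[C@@H]2C3=C1CCC(CO[Si](c4ccccc4)(c4ccccc4)C(C)(C)C)=C3 | intermediate
18 | 8-hydroxy C12 dimethylamide | CC[Si](CC)(CC)O[C@@H]1C[C@@H](O)[C@@H](CC(=O)N(C)C)C2=C1CCC(CO[Si](c3ccccc3)(c3ccccc3)C(C)(C)C)=C2 | intermediate
19 | 8-O-TBS ether of 18 | CC[Si](CC)(CC)O[C@@H]1C[C@@H](O[Si](C)(C)C(C)(C)C)[C@@H](CC(=O)N(C)C)C2=C1CCC(CO[Si](c3ccccc3)(c3ccccc3)C(C)(C)C)=C2 | intermediate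
20 | dienol with free 10-OH | O[C@@H]1C[C@@H](O[Si](C)(C)C(C)(C)C)[C@@H](CC(=O)N(C)C)C2=C1CCC(CO[Si](c3ccccc3)(c3ccccc3)C(C)(C)C)=C2 | intermediate
21 | 1,6-epoxy-10-ol (epoxide syn to 10-OH, anti to C7/C8 substituents) | O[C@@H]1C[C@@H](O[Si](C)(C)C(C)(C)C)[C@@H](CC(=O)N(C)C)[C@]23O[C@]12CCC(CO[Si](c4ccccc4)(c4ccccc4)C(C)(C)C)=C3 | intermediate
22 | 1,6-epoxy-10-ketone (key-step precursor) | O=C1C[C@@H](O[Si](C)(C)C(C)(C)C)[C@@H](CC(=O)N(C)C)[C@]23O[C@]12CCC(CO[Si](c4ccccc4)(c4ccccc4)C(C)(C)C)=C3 | intermediate
23 | tosylhydrazone of 22 | Cc1ccc(cc1)S(=O)(=O)NN=C1C[C@@H](O[Si](C)(C)C(C)(C)C)[C@@H](CC(=O)N(C)C)[C@]23O[C@]12CCC(CO[Si](c4ccccc4)(c4ccccc4)C(C)(C)C)=C3 | intermediate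
24 | ten-membered enynone (key-step product) | O=C1/C=C(/CO[Si](c2ccccc2)(c2ccccc2)C(C)(C)C)CCC#CC[C@@H](O[Si](C)(C)C(C)(C)C)[C@H]1CC(=O)N(C)C | intermediate
25 | (6S)-allylic alcohol | O[C@H]1/C=C(/CO[Si](c2ccccc2)(c2ccccc2)C(C)(C)C)CCC#CC[C@@H](O[Si](C)(C)C(C)(C)C)[C@H]1CC(=O)N(C)C | intermediate
26 | (6S)-allylic mesylate | CS(=O)(=O)O[C@H]1/C=C(/CO[Si](c2ccccc2)(c2ccccc2)C(C)(C)C)CCC#CC[C@@H](O[Si](C)(C)C(C)(C)C)[C@H]1CC(=O)N(C)C | intermediate
27 | (6R)-iminium ether mesylate | C1C(=[N+](C)C)O[C@@H]2/C=C(/CO[Si](c3ccccc3)(c3ccccc3)C(C)(C)C)CCC#CC[C@@H](O[Si](C)(C)C(C)(C)C)[C@@H]12.CS(=O)(=O)[O-] | intermediate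
28 | trans-fused (6R)-6,12-lactone | C1C(=O)O[C@@H]2/C=C(/CO[Si](c3ccccc3)(c3ccccc3)C(C)(C)C)CCC#CC[C@@H](O[Si](C)(C)C(C)(C)C)[C@@H]12 | intermediate
29 | Eschenmoser's salt (N,N-dimethylmethyleneiminium iodide) | C[N+](C)=C.[I-] | starting material
30 | lithium enolate of 28 | C1=C([O-])O[C@@H]2/C=C(/CO[Si](c3ccccc3)(c3ccccc3)C(C)(C)C)CCC#CC[C@@H](O[Si](C)(C)C(C)(C)C)[C@@H]12.[Li+] | intermediate
31 | C11 dimethylaminomethyl lactone (C11 epimers, of no consequence) | CN(C)CC1C(=O)O[C@@H]2/C=C(/CO[Si](c3ccccc3)(c3ccccc3)C(C)(C)C)CCC#CC[C@@H](O[Si](C)(C)C(C)(C)C)[C@@H]12 | intermediate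
32 | trimethylammonium iodide of 31 | C[N+](C)(C)CC1C(=O)O[C@@H]2/C=C(/CO[Si](c3ccccc3)(c3ccccc3)C(C)(C)C)CCC#CC[C@@H](O[Si](C)(C)C(C)(C)C)[C@@H]12.[I-] | intermediate
33 | α-methylene lactone (8-OTBS, 15-OTBDPS) | C=C1C(=O)O[C@@H]2/C=C(/CO[Si](c3ccccc3)(c3ccccc3)C(C)(C)C)CCC#CC[C@@H](O[Si](C)(C)C(C)(C)C)[C@@H]12 | intermediate
34 | 8-hydroxy α-methylene lactone | C=C1C(=O)O[C@@H]2/C=C(/CO[Si](c3ccccc3)(c3ccccc3)C(C)(C)C)CCC#CC[C@@H](O)[C@@H]12 | intermediate
35 | 8-O-dimethylsilyl ether of 34 | C=C1C(=O)O[C@@H]2/C=C(/CO[Si](c3ccccc3)(c3ccccc3)C(C)(C)C)CCC#CC[C@@H](O[SiH](C)C)[C@@H]12 | intermediate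
36 | cyclic vinylsiloxane O8–SiMe2–C10 | C=C1C(=O)O[C@@H]2/C=C(/CO[Si](c4ccccc4)(c4ccccc4)C(C)(C)C)CC/C=C3\C[C@@H](O[Si]3(C)C)[C@@H]12 | intermediate
37 | C10 vinyl iodide, 8-OH | C=C1C(=O)O[C@@H]2/C=C(/CO[Si](c3ccccc3)(c3ccccc3)C(C)(C)C)CC/C=C(/I)C[C@@H](O)[C@@H]12 | intermediate
38 | isovaleric anhydride | CC(C)CC(=O)OC(=O)CC(C)C | starting material
39 | C10 vinyl iodide, 8-O-isovalerate | C=C1C(=O)O[C@@H]2/C=C(/CO[Si](c3ccccc3)(c3ccccc3)C(C)(C)C)CC/C=C(/I)C[C@@H](OC(=O)CC(C)C)[C@@H]12 | intermediate
40 | 15-O-TBDPS ether of the target | C=C1C(=O)O[C@@H]2/C=C(/CO[Si](c3ccccc3)(c3ccccc3)C(C)(C)C)CC/C=C(/CO)C[C@@H](OC(=O)CC(C)C)[C@@H]12 | intermediate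
41 | CNP0199826.1, (6R,7R,8R) | C=C1C(=O)O[C@@H]2/C=C(/CO)CC/C=C(/CO)C[C@@H](OC(=O)CC(C)C)[C@@H]12 | target

Total step count: 24. Longest linear sequence: 24 steps (from 1).

Steps most likely to fail

Step 15. The acid may open the vinyl epoxide before the hindered C10 ketone has condensed, or condensation may be too slow. The fallback sets out from 22 and keeps the same C1–C6 cleavage but triggers it thermally under neutral conditions. Condensation of 22 with 1-amino-2-phenylaziridine (as its acetate, CH2Cl2, 0 °C) would give the N-aziridinyl imine F1. On warming in toluene, F1 loses styrene and nitrogen and fragments to 24, where the route is rejoined.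

Step 16. Hydride may add to both faces of the C6 carbonyl, or mainly to the face not predicted. The fallback sets out from 24 and makes the two epimers converge. After separation, 25 goes on as in step 17. The (6R)-allylic alcohol F2 already carries its oxygen in the final configuration and would be closed with retention by acid-catalysed acyl substitution at the amide (TsOH·H2O, toluene, 60 °C). This gives the same lactone 28.

Step 2. Racemisation of C7 may lag behind reduction, or the catalyst may discriminate poorly between the two alkyl-type flanks of the ketone, which would erode enantiomeric purity. The fallback sets out from 4 and replaces asymmetric catalysis by resolution.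
- Reduction with LiBH(s-Bu)3 (THF, −78 °C) anti to the side chain would give the racemic cis-lactone F3.
- Aminolysis of F3 with (R)-1-phenylethylamine and AlMe3 gives two separable diastereomeric hydroxy amides.
- The (R)-1-phenylethyl hydroxy amide F4, which has the C7/C8 configuration of 6, is relactonised (TsOH·H2O, toluene, reflux) to 6.

Further compounds
F1 | step 15 | N-(2-phenylaziridin-1-yl)imine of 22 | c1ccccc1C1CN1N=C1C[C@@H](O[Si](C)(C)C(C)(C)C)[C@@H](CC(=O)N(C)C)[C@]23O[C@]12CCC(CO[Si](c4ccccc4)(c4ccccc4)C(C)(C)C)=C3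
F2 | step 16 | (6R)-allylic alcohol, C6 epimer of 25 | O[C@@H]1/C=C(/CO[Si](c2ccccc2)(c2ccccc2)C(C)(C)C)CCC#CC[C@@H](O[Si](C)(C)C(C)(C)C)[C@H]1CC(=O)N(C)C
F3 | step 2 | racemic cis-lactone (±)-6, relative configuration shown | C1C[C@@H](OC(=O)C2)[C@@H]2c3cc(OC)ccc31
F4 | step 2 | 2-[(1S,2R)-2-hydroxy-7-methoxy-1,2,3,4-tetrahydronaphthalen-1-yl]-N-[(R)-1-phenylethyl]acetamide | C1C[C@@H](O)[C@@H](CC(=O)N[C@H](C)c2ccccc2)c3cc(OC)ccc31
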